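**Retrosynthetic overview** (A = hydroquinone-derived ring, B = para-phenylene, C = catechol-derived ring, D = meta-phenylene)
1. Target ⇒ O-demethylation and C=C hydrogenation of a macrocyclic stilbene. The 18-membered ring is the only ring made, and it is closed late by McMurry coupling of the A-CHO and B-CHO groups (A–C2–B bridge).
2. Open dialdehyde ⇒ saturation of a diarylalkyne ⇒ Sonogashira union of two diaryl ether halves of about equal size, A–O–D alkyne plus B–O–C iodide (C–C2–D bridge).
3. A–O–D half ⇒ SNAr of 2-fluoro-5-methoxybenzaldehyde (4-fluorophenol: methylation, lithiation next to F, DMF) with 3-ethynylphenol (3-iodophenol plus TMS-acetylene).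
4. B–O–C half ⇒ iodination para to OMe of 4-(2-methoxyphenoxy)benzaldehyde ⇒ SNAr of 4-fluorobenzaldehyde (from 1-bromo-4-fluorobenzene) with guaiacol (from catechol).
5. Ring order: the four benzene rings are bought and the macrocycle is formed in step 12.

Assumption: the SMILES has no stereodescriptor and the molecule has no stereocentre. The macrocycle is taken as conformationally mobile at room temperature, so it is treated as achiral and no enantioselective step is needed.

**Step 1**
Reactants: 1 4-fluorophenol
Product: 2 4-fluoroanisole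
Conditions: MeI (1.2 equiv), K2CO3 (1.5 equiv), acetone, reflux
Reagents that add atoms: iodomethane, CI
Why: Williamson ether synthesis (phenoxide SN2 on MeI) installs a methyl ether that protects the ring-A oxygen and tolerates BuLi, Pd, Ti and H2 until the last step.

**Step 2**
Reactants: 2 4-fluoroanisole
Product: 5 2-fluoro-5-methoxybenzaldehyde, via (2-fluoro-5-methoxyphenyl)lithium 3 (not isolated), via lithium (dimethylamino)(2-fluoro-5-methoxyphenyl)methanolate 4 (not isolated)
Conditions: n-BuLi (1.05 equiv), PMDTA (1.05 equiv), THF, −78 °C, 2 h; DMF (1.5 equiv), −78 → 0 °C; 1 M HCl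
Reagents that add atoms: N,N-dimethylformamide, CN(C)C=O
Why: Directed ortho-metalation with PMDTA-complexed BuLi is acidity-controlled and removes the proton next to F rather than next to OMe, the aryllithium resists benzyne loss at −78 °C, and Bouveault-type formylation with DMF stops at adduct 4 until the acid quench.

**Step 3**
Reactants: 6 3-iodophenol; 7 ethynyl(trimethyl)silane (TMS-acetylene)
Product: 8 3-[(trimethylsilyl)ethynyl]phenol
Conditions: PdCl2(PPh3)2 (2 mol %), CuI (4 mol %), Et3N, THF, rt, degassed
Reagents that add atoms: none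
Why: Sonogashira coupling of an aryl iodide runs at room temperature, tolerates the free phenol, and the TMS cap prevents double arylation.

**Step 4**
Reactants: 8 3-[(trimethylsilyl)ethynyl]phenol
Product: 9 3-ethynylphenol
Conditions: K2CO3 (0.2 equiv), MeOH, rt
Reagents that add atoms: none
Why: Base-catalysed protodesilylation (methanolysis of the C(sp)–Si bond) frees the terminal alkyne without touching anything else.

**Step 5**
Reactants: 5 2-fluoro-5-methoxybenzaldehyde; 9 3-ethynylphenol
Product: 10 2-(3-ethynylphenoxy)-5-methoxybenzaldehyde (A–O–D half)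
Conditions: K2CO3 (1.5 equiv), DMF, 110 °C, N2, 12–16 h
Reagents that add atoms: none
Why: SNAr (addition–elimination) works because the ortho-formyl group stabilises the Meisenheimer adduct and fluoride leaves well, while K2CO3 is too weak to metalate the alkyne.

**Step 6**
Reactants: 11 1-bromo-4-fluorobenzene
Product: 14 4-fluorobenzaldehyde, via (4-fluorophenyl)magnesium bromide 12 (not isolated), via bromomagnesium (dimethylamino)(4-fluorophenyl)methanolate 13 (not isolated)
Conditions: Mg turnings, THF, rt → 40 °C; DMF (1.3 equiv), 0 °C → rt; 1 M HCl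
Reagents that add atoms: N,N-dimethylformamide, CN(C)C=O
Why: Mg inserts only into the C–Br bond, and the Bouveault aldehyde synthesis with DMF gives the aldehyde after hydrolysis of the stable hemiaminolate.

**Step 7**
Reactants: 15 catechol (benzene-1,2-diol)
Product: 16 guaiacol (2-methoxyphenol)
Conditions: catechol (1.5 equiv), MeI (1.0 equiv), K2CO3 (1.0 equiv), acetone, reflux, N2; distillation
Reagents that add atoms: iodomethane, CI
Why: Williamson mono-O-methylation is favoured because catechol is more acidic than guaiacol and is used in excess, so the limiting MeI meets mainly the catechol mono-anion.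

**Step 8**
Reactants: 14 4-fluorobenzaldehyde; 16 guaiacol
Product: 17 4-(2-methoxyphenoxy)benzaldehyde
Conditions: K2CO3 (1.5 equiv), DMF, 120 °C
Reagents that add atoms: none
Why: SNAr on a fluoroarene activated by a para-formyl group is a reliable way to make this diaryl ether.

**Step 9**
Reactants: 17 4-(2-methoxyphenoxy)benzaldehyde
Product: 18 4-(5-iodo-2-methoxyphenoxy)benzaldehyde (B–O–C half)
Conditions: NIS (1.1 equiv), TFA (0.3–1 equiv), MeCN, rt → 40 °C, dark
Reagents that add atoms: N-iodosuccinimide, O=C1CCC(=O)N1I
Why: In this electrophilic aromatic iodination OMe is the strongest donor and directs para, the 4-formylphenoxy group is a much weaker director, and the formyl-bearing ring is deactivated.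

**Step 10**
Reactants: 10 2-(3-ethynylphenoxy)-5-methoxybenzaldehyde; 18 4-(5-iodo-2-methoxyphenoxy)benzaldehyde
Product: 19 2-[3-({3-(4-formylphenoxy)-4-methoxyphenyl}ethynyl)phenoxy]-5-methoxybenzaldehyde
Conditions: PdCl2(PPh3)2 (3 mol %), CuI (5 mol %), Et3N–THF 1:3, degassed, rt → 45 °C
Reagents that add atoms: none
Why: Sonogashira cross-coupling joins the two halves at the future C–D bridge under mild conditions that both aldehydes tolerate, and oxygen exclusion suppresses Glaser dimerisation.

**Step 11**
Reactants: 19 diarylalkyne dialdehyde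
Product: 21 2-[3-[2-[3-(4-formylphenoxy)-4-methoxyphenyl]ethyl]phenoxy]-5-methoxybenzaldehyde, via 2-[3-[(Z)-2-[3-(4-formylphenoxy)-4-methoxyphenyl]ethenyl]phenoxy]-5-methoxybenzaldehyde 20 (not isolated)
Conditions: H2 (1 atm), 10 % Pd/C, Ph2S (0.01–0.05 equiv), EtOAc, rt
Reagents that add atoms: none
Why: Chemoselective catalytic hydrogenation on sulfide-poisoned Pd/C still saturates the alkyne through the cis-alkene but no longer reduces aromatic aldehydes, which gives the flexible bridge needed for ring closure.

**Step 12**
Reactants: 21 bibenzyl dialdehyde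
Product: 23 macrocyclic stilbene (18-membered ring with A–CH=CH–B and C–CH2CH2–D bridges, OMe on A and C, E/Z mixture), via macrocyclic titanium 1,2-diolate (pinacolate, diastereomer mixture) 22 (not isolated)
Conditions: TiCl4 (12 equiv), Zn dust (24 equiv), pyridine, THF, reflux; 21 added by syringe pump over 20 h (final about 1–2 mM)
Reagents that add atoms: none
Why: In the intramolecular McMurry coupling low-valent Ti joins the two aryl aldehydes to a pinacolate that is deoxygenated at reflux, pseudo-high dilution favours the ring over oligomers, and the alkene geometry is erased in step 13.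

**Step 13**
Reactants: 23 macrocyclic stilbene
Product: 24 di-O-methyl ether of the target (both bridges CH2CH2)
Conditions: H2 (1 atm), 10 % Pd/C, EtOAc–EtOH, rt
Reagents that add atoms: none
Why: Catalytic hydrogenation converts both stilbene isomers into the same bibenzyl, and nothing else in the molecule is reducible or hydrogenolysable.

**Step 14**
Reactants: 24 di-O-methyl ether of the target
Product: 26 target CNP0135015.0, via bis(dibromoboryl) ether of the target 25 (not isolated)
Conditions: BBr3 (6 equiv), CH2Cl2, −78 °C → rt; ice/H2O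
Reagents that add atoms: none
Why: In Lewis-acid ether cleavage bromide attacks only the sp3 methyl carbon of the BBr3-complexed anisoles, so both diaryl ethers survive and hydrolysis of 25 frees the two phenols.

**Compound list**
1 | 4-fluorophenol | Oc1ccc(F)cc1 | starting material
2 | 4-fluoroanisole | COc1ccc(F)cc1 | intermediate
3 | (2-fluoro-5-methoxyphenyl)lithium | COc1ccc(F)c([Li])c1 | intermediate (not isolated)
4 | lithium (dimethylamino)(2-fluoro-5-methoxyphenyl)methanolate (racemic) | COc1ccc(F)c(C(O[Li])N(C)C)c1 | intermediate (not isolated)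
5 | 2-fluoro-5-methoxybenzaldehyde | COc1ccc(F)c(C=O)c1 | intermediate
6 | 3-iodophenol | Oc1cccc(I)c1 | starting material
7 | ethynyl(trimethyl)silane | C#C[Si](C)(C)C | starting material
8 | 3-[(trimethylsilyl)ethynyl]phenol | C[Si](C)(C)C#Cc1cccc(O)c1 | intermediate
9 | 3-ethynylphenol | C#Cc1cccc(O)c1 | intermediate
10 | 2-(3-ethynylphenoxy)-5-methoxybenzaldehyde | COc1ccc(Oc2cccc(C#C)c2)c(C=O)c1 | intermediate
11 | 1-bromo-4-fluorobenzene | Fc1ccc(Br)cc1 | starting material
12 | (4-fluorophenyl)magnesium bromide | Fc1ccc([Mg]Br)cc1 | intermediate (not isolated)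
13 | bromomagnesium (dimethylamino)(4-fluorophenyl)methanolate (racemic) | CN(C)C(O[Mg]Br)c1ccc(F)cc1 | intermediate (not isolated)
14 | 4-fluorobenzaldehyde | O=Cc1ccc(F)cc1 | intermediate
15 | catechol | Oc1ccccc1O | starting material
16 | guaiacol (2-methoxyphenol) | COc1ccccc1O | intermediate
17 | 4-(2-methoxyphenoxy)benzaldehyde | COc1ccccc1Oc1ccc(C=O)cc1 | intermediate
18 | 4-(5-iodo-2-methoxyphenoxy)benzaldehyde | COc1ccc(I)cc1Oc1ccc(C=O)cc1 | intermediate
19 | 2-[3-({3-(4-formylphenoxy)-4-methoxyphenyl}ethynyl)phenoxy]-5-methoxybenzaldehyde | COc1ccc(Oc2cccc(C#Cc3ccc(OC)c(Oc4ccc(C=O)cc4)c3)c2)c(C=O)c1 | intermediate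
20 | 2-[3-[(Z)-2-[3-(4-formylphenoxy)-4-methoxyphenyl]ethenyl]phenoxy]-5-methoxybenzaldehyde | COc1ccc(Oc2cccc(/C=C\c3ccc(OC)c(Oc4ccc(C=O)cc4)c3)c2)c(C=O)c1 | intermediate (not isolated)
21 | 2-[3-[2-[3-(4-formylphenoxy)-4-methoxyphenyl]ethyl]phenoxy]-5-methoxybenzaldehyde | COc1ccc(Oc2cccc(CCc3ccc(OC)c(Oc4ccc(C=O)cc4)c3)c2)c(C=O)c1 | intermediate
22 | macrocyclic titanium 1,2-diolate (simplest formal drawing, diastereomer mixture) | COc1ccc2c(c1)C3O[Ti]OC3c4ccc(cc4)Oc5cc(ccc5OC)CCc6cccc(c6)O2 | intermediate (not isolated)
23 | macrocyclic stilbene, di-O-methyl (E/Z mixture, geometry not specified) | COc1ccc2c(c1)C=Cc1ccc(cc1)Oc1cc(ccc1OC)CCc1cccc(c1)O2 | intermediate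
24 | di-O-methyl ether of the target | COc1ccc2c(c1)CCc1ccc(cc1)Oc1cc(ccc1OC)CCc1cccc(c1)O2 | intermediate
25 | bis(dibromoboryl) ether of the target | BrB(Br)Oc1ccc2c(c1)CCc1ccc(cc1)Oc1cc(ccc1OB(Br)Br)CCc1cccc(c1)O2 | intermediate (not isolated)
26 | CNP0135015.0 (achiral, C28H24O4) | Oc1ccc2c(c1)CCc1ccc(cc1)Oc1cc(ccc1O)CCc1cccc(c1)O2 | target

**Total step count:** 14
**Longest linear sequence:** 8 steps (for example 1 → 2 → 5 → 10 → 11 → 12 → 13 → 14; all four arms have the same length)

**Three steps most likely to fail**

Step 12 (McMurry macrocyclisation) may give oligomers, stop at the pinacol, or close the ring in low yield. The fallback sets out from 21 and replaces reductive carbonyl coupling with olefin metathesis. Double Wittig methylenation of 21 (MePPh3Br, KOtBu, THF, 0 °C) gives the bis-styrene 2-ethenyl-1-{3-[2-(3-(4-ethenylphenoxy)-4-methoxyphenyl)ethyl]phenoxy}-4-methoxybenzene F1. Ring-closing metathesis (Grubbs II, 10 mol %, toluene, 1 mM, 80 °C) then closes the ring with loss of ethene. The fallback comes back to the route at 23.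

Step 5 (SNAr) has two weaknesses: the fluoroarene is deactivated by its para-OMe group, and the free alkyne sits in hot base where phenoxide could add to it. The fallback sets out from 6 (with 5) and carries the alkyne through the ether formation in masked form. Sonogashira coupling of 6 with (triisopropylsilyl)acetylene gives 3-[(triisopropylsilyl)ethynyl]phenol F2. This withstands forcing SNAr with 5 (Cs2CO3, DMAc, 140 °C) to give 5-methoxy-2-{3-[(triisopropylsilyl)ethynyl]phenoxy}benzaldehyde F3. TBAF (THF, 0 °C) removes the silyl group, and the fallback comes back to the route at 10.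

Step 9 (iodination) may be slow because the meta-aryloxy group is inductively withdrawing, and it may give regioisomers. The fallback sets out from 14 and 15 and uses a free phenol as the directing group. SNAr of 14 with excess catechol 15 (3 equiv, K2CO3, DMF, 100 °C, N2) gives 4-(2-hydroxyphenoxy)benzaldehyde F4. The much more activated phenol is iodinated para to OH (NIS, cat. p-TsOH, MeCN, rt) to give 4-(2-hydroxy-5-iodophenoxy)benzaldehyde F5. O-methylation (MeI, K2CO3, acetone) brings the fallback back to the route at 18.

**Further compounds**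
F1 | step 12 | 2-ethenyl-1-{3-[2-(3-(4-ethenylphenoxy)-4-methoxyphenyl)ethyl]phenoxy}-4-methoxybenzene | COc1ccc(Oc2cccc(CCc3ccc(OC)c(Oc4ccc(C=C)cc4)c3)c2)c(C=C)c1
F2 | step 5 | 3-[(triisopropylsilyl)ethynyl]phenol | CC(C)[Si](C#Cc1cccc(O)c1)(C(C)C)C(C)C
F3 | step 5 | 5-methoxy-2-{3-[(triisopropylsilyl)ethynyl]phenoxy}benzaldehyde | COc1ccc(Oc2cccc(C#C[Si](C(C)C)(C(C)C)C(C)C)c2)c(C=O)c1
F4 | step 9 | 4-(2-hydroxyphenoxy)benzaldehyde | O=Cc1ccc(Oc2ccccc2O)cc1
F5 | step 9 | 4-(2-hydroxy-5-iodophenoxy)benzaldehyde | O=Cc1ccc(Oc2cc(I)ccc2O)cc1
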